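**Retrosynthetic overview**
- The target is reached from its C2-symmetric bis(β-hydroxy ketone) "dimer" by oxidising one benzylic carbinol; that half becomes the 2-acetyl-1-naphthol.
- Both rings A and all four stereocentres come from a two-fold proline aldol (C1–C2 bonds) of a biaryl dialdehyde bis-enone.
- The aldehyde carbons and C4 side chains are put on a protected 4,4'-dimethylbiphenyl-2,2'-diol by lithiation/formylation/lateral lithiation with 4-methoxypent-3-en-2-one.
- The biphenol comes from aromatising 6,6'-linked bis(3-methylcyclohex-2-enone), made by oxidative radical dimerisation of the kinetic enolate of 3-methylcyclohex-2-enone. The C7–C7' bond is thus made first, as an sp3–sp3 bond.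
- Ring order: the two rings B (enone carbocycles, joined, then aromatised), then the two rings A (aldol), then one ring A aromatised by the last oxidation.

Assumption: the biaryl axis (one OH and one H ortho on each ring) is not a stereogenic element, and in two-fold steps both identical halves react in the same pot, so half-converted species are not numbered separately.

Commercial starting materials: 1 (C7H10O) and 6 (C6H10O2).

**Step 1**
Reactants: 1 3-methylcyclohex-2-en-1-one (2 equiv)
Product: 3 4,4'-dimethyl-[1,1'-bi(cyclohexane)]-3,3'-diene-2,2'-dione (dl/meso mixture), via lithium dienolate 2 (not isolated)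
Conditions: LiN(i-Pr)2 (1.05 equiv, commercial solution), THF, −78 °C; then FeCl3 (1.1 equiv), DMF, −78 °C → rt
Reagents that add atoms: none
Why: Kinetic deprotonation gives only the cross-conjugated C6 enolate, one-electron oxidation by trivalent iron turns it into an α-keto radical whose only spin-bearing carbon is C6, and radical coupling (oxidative enolate dimerisation of the Saegusa/Frazier–Harlow type) forms the future C7–C7' bond regiospecifically; the two new stereocentres are erased in step 2.

**Step 2**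
Reactants: 3 4,4'-dimethyl-[1,1'-bi(cyclohexane)]-3,3'-diene-2,2'-dione
Product: 4 4,4'-dimethyl-[1,1'-biphenyl]-2,2'-diol
Conditions: Pd(O2CCF3)2 (5 mol %), 2-(dimethylamino)pyridine (10 mol %), TsOH·H2O (20 mol %), O2 (1 atm), DMSO, 80 °C
Reagents that add atoms: none
Why: Aerobic Pd-catalysed dehydrogenation of cyclohexenones (Pd enolate, β-hydride elimination, dienone–phenol tautomerisation; Stahl-type) aromatises both rings B and turns the sp3–sp3 bond into the biaryl bond ortho to each OH.

**Step 3**
Reactants: 4 4,4'-dimethyl-[1,1'-biphenyl]-2,2'-diol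
Product: 5 2,2'-bis(1-ethoxyethoxy)-4,4'-dimethyl-1,1'-biphenyl
Conditions: ethyl vinyl ether (6 equiv), PPTS (10 mol %), CH2Cl2, rt
Reagents that add atoms: ethyl vinyl ether C=COCC
Why: Acid-catalysed addition of the phenols to the enol ether gives acetal-type (1-ethoxyethyl) ethers that survive alkyllithiums, direct ortho-lithiation and fall off in dilute acid.

**Step 4**
Reactants: 5 2,2'-bis(1-ethoxyethoxy)-4,4'-dimethyl-1,1'-biphenyl; 6 (E)-4-methoxypent-3-en-2-one (3 equiv)
Product: 11 2,2'-dihydroxy-4,4'-bis[(2E)-2-methyl-4-oxopent-2-en-1-yl]-[1,1'-biphenyl]-3,3'-dicarbaldehyde (E major; alkene isomers converge in step 5), via aryl dilithium 7 (not isolated), via amino alkoxide 8 (not isolated), via benzylic dilithium 9 (not isolated), via tetraalkoxide adduct 10 (not isolated)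
Conditions: n-BuLi (2.2 equiv), TMEDA, THF, 0 °C; DMF (2.2 equiv), −78 °C; s-BuLi (2.4 equiv), −78 → −40 °C; 6, −78 °C; then 1 M HCl, THF, 0 °C → rt
Reagents that add atoms: N,N-dimethylformamide CN(C)C=O; water O
Why: Directed ortho-metalation lithiates the only free position ortho to each acetal oxygen, DMF converts it into a lithium α-(dimethylamino)alkoxide that masks the aldehyde and directs lateral lithiation of the neighbouring methyl (Comins-type in situ protection), the benzylic lithium adds to the vinylogous ester 6, and dilute acid releases the aldehyde, performs the Stork–Danheiser hydrolysis/dehydration to the transposed enone and cleaves the acetal ethers in the same work-up.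

**Step 5**
Reactants: 11 2,2'-dihydroxy-4,4'-bis[(2E)-2-methyl-4-oxopent-2-en-1-yl]-[1,1'-biphenyl]-3,3'-dicarbaldehyde
Product: 12 1,1'-[(1S,1'S,2R,2'R)-1,1',8,8'-tetrahydroxy-3,3'-dimethyl-1,1',2,2'-tetrahydro-[7,7'-binaphthalene]-2,2'-diyl]di(ethan-1-one)
Conditions: (R)-proline (40 mol %), DMSO, rt
Reagents that add atoms: none
Why: Proposed new method: (R)-proline condenses with each methyl ketone to a linear dienamine whose α-carbon (C2) can reach the neighbouring aldehyde only through a six-membered ring, and the acid-directed Houk–List transition state of an enolexo aldolisation should give the trans (anti) β-hydroxy ketone with (1S,2R) configuration at both ends (mirror image of the known (S)-proline anti sense), the closest known reactions being List's proline-catalysed 6-enolexo aldolisation and dienamine catalysis of enones; statistical (Horeau) amplification in the two-fold reaction diverts the minor enantiomeric sense into the separable meso-type diastereomer.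

**Step 6**
Reactants: 12 1,1'-[(1S,1'S,2R,2'R)-1,1',8,8'-tetrahydroxy-3,3'-dimethyl-1,1',2,2'-tetrahydro-[7,7'-binaphthalene]-2,2'-diyl]di(ethan-1-one)
Product: 14 1-[(1S,2R)-7-(7-acetyl-1,8-dihydroxy-6-methylnaphthalen-2-yl)-1,8-dihydroxy-3-methyl-1,2-dihydronaphthalen-2-yl]ethan-1-one (target), via keto tautomer 13 (not isolated)
Conditions: activated MnO2 (5 equiv), CH2Cl2, 0 °C → rt, stopped at ca. 55 % conversion; recovered 12 recycled
Reagents that add atoms: none
Why: MnO2 oxidises benzylic alcohols next to free phenols, the resulting cyclic β-diketone 13 tautomerises at once to the aromatic 2-acetyl-1-naphthol, and because both ends of 12 are identical a single oxidation at either end gives the same product (statistical mono-oxidation) while the untouched half keeps its (1S,2R) centres.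

**Compound list**
1 | 3-methylcyclohex-2-en-1-one | CC1=CC(=O)CCC1 | starting material
2 | lithium 5-methylcyclohexa-1,5-dien-1-olate (kinetic C6 enolate of 1) | [Li]OC1=CCCC(C)=C1 | intermediate
3 | 4,4'-dimethyl-[1,1'-bi(cyclohexane)]-3,3'-diene-2,2'-dione, i.e. 6,6'-linked bis(3-methylcyclohex-2-enone), dl/meso mixture | CC1=CC(=O)C(CC1)C1CCC(C)=CC1=O | intermediate
4 | 4,4'-dimethyl-[1,1'-biphenyl]-2,2'-diol | Cc1ccc(-c2ccc(C)cc2O)c(O)c1 | intermediate
5 | 2,2'-bis(1-ethoxyethoxy)-4,4'-dimethyl-1,1'-biphenyl (acetal centres unassigned, mixture) | CCOC(C)Oc1cc(C)ccc1-c1ccc(C)cc1OC(C)OCC | intermediate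
6 | (E)-4-methoxypent-3-en-2-one | CO/C(C)=C/C(C)=O | starting material
7 | [2,2'-bis(1-ethoxyethoxy)-4,4'-dimethyl-[1,1'-biphenyl]-3,3'-diyl]dilithium | CCOC(C)Oc1c([Li])c(C)ccc1-c1ccc(C)c([Li])c1OC(C)OCC | intermediate
8 | dilithium bis[(dimethylamino)methanolate] of the 3,3'-diformyl compound (lithium hemiaminal alkoxide at each CHO carbon) | CCOC(C)Oc1c(C(O[Li])N(C)C)c(C)ccc1-c1ccc(C)c(C(O[Li])N(C)C)c1OC(C)OCC | intermediate
9 | 4,4'-bis(lithiomethyl) derivative of 8 | CCOC(C)Oc1c(C(O[Li])N(C)C)c(C[Li])ccc1-c1ccc(C[Li])c(C(O[Li])N(C)C)c1OC(C)OCC | intermediate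
10 | tetralithium bis-adduct of 9 with 6 (each benzylic carbon bonded to the former carbonyl carbon of 6; E enol ether kept) | CCOC(C)Oc1c(C(O[Li])N(C)C)c(CC(C)(O[Li])/C=C(\C)OC)ccc1-c1ccc(CC(C)(O[Li])/C=C(\C)OC)c(C(O[Li])N(C)C)c1OC(C)OCC | intermediate
11 | 2,2'-dihydroxy-4,4'-bis[(2E)-2-methyl-4-oxopent-2-en-1-yl]-[1,1'-biphenyl]-3,3'-dicarbaldehyde | C/C(Cc1ccc(-c2ccc(C/C(C)=C/C(C)=O)c(C=O)c2O)c(O)c1C=O)=C\C(C)=O | intermediate
12 | 1,1'-[(1S,1'S,2R,2'R)-1,1',8,8'-tetrahydroxy-3,3'-dimethyl-1,1',2,2'-tetrahydro-[7,7'-binaphthalene]-2,2'-diyl]di(ethan-1-one) (OH and acetyl trans in each half) | Oc1c(-c2ccc3c(c2O)[C@@H](O)[C@H](C(C)=O)C(C)=C3)ccc2c1[C@@H](O)[C@H](C(C)=O)C(C)=C2 | intermediate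
13 | keto tautomer of the target: one half is 2-acetyl-8-hydroxy-3-methylnaphthalen-1(2H)-one, the other half unchanged (1S,2R) | CC(=O)[C@@H]1C(C)=Cc2ccc(-c3ccc4c(c3O)[C@@H](O)[C@H](C(C)=O)C(C)=C4)c(O)c2C1=O | intermediate
14 | 1-[(1S,2R)-7-(7-acetyl-1,8-dihydroxy-6-methylnaphthalen-2-yl)-1,8-dihydroxy-3-methyl-1,2-dihydronaphthalen-2-yl]ethan-1-one | CC(=O)c1c(C)cc2ccc(-c3ccc4c(c3O)[C@@H](O)[C@H](C(C)=O)C(C)=C4)c(O)c2c1O | target

**Step count**
Total: 6 steps. Longest linear sequence: 6 steps (1 → 14).

**The three steps most likely to fail**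

Step 4 (four-stage lithiation cascade on a dimer). The simple dimethylamino alkoxide may direct the lateral lithiation poorly, or 6 may be enolised instead of attacked. The fallback sets out from 4 and introduces the aldehyde without organolithium chemistry. Magnesium-phenoxide-directed ortho-formylation (MgCl2, Et3N, paraformaldehyde, MeCN, reflux) gives 2,2'-dihydroxy-4,4'-dimethyl-[1,1'-biphenyl]-3,3'-dicarbaldehyde F1. MOMCl/i-Pr2NEt then gives 2,2'-bis(methoxymethoxy)-4,4'-dimethyl-[1,1'-biphenyl]-3,3'-dicarbaldehyde F2. The isolated dialdehyde is protected in situ with the chelating amide LiN(CH3)CH2CH2N(CH3)2 as the chelated bis(α-amino alkoxide) F3, laterally lithiated with n-BuLi to the benzylic dilithium compound F4, and added to 6 to give the tetraalkoxide bis-adduct F5. Aqueous HCl/MeOH releases the aldehyde, transposes the enone and removes the methoxymethyl groups, and the sequence comes back to the route at 11.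

Step 5 (two-fold asymmetric aldol on a free salicylaldehyde). Risks are low turnover, the wrong facial sense, and amine-promoted loss of water to the naphthalene. The fallback sets out from 11 and replaces enamine catalysis by a Lewis-acid Mukaiyama aldol. TBSOTf/Et3N (CH2Cl2, 0 °C) silylates both phenols and both dienolisable ketones to the tetrasilyl bis(2-silyloxydiene) 2,2'-bis(tert-butyldimethylsilyloxy)-4,4'-bis[2-methyl-4-(tert-butyldimethylsilyloxy)penta-1,3-dien-1-yl]-[1,1'-biphenyl]-3,3'-dicarbaldehyde F6. Ti(Oi-Pr)4/BINOL (20 mol %, CH2Cl2, −40 °C; the BINOL enantiomer is chosen for the 1S carbinol) closes both rings at the α-carbon with silyl transfer to the new carbinol oxygens, giving the tetrakis(tert-butyldimethylsilyl) ether of 12 F7. HF·pyridine (THF, 0 °C) removes the silyl groups and the sequence comes back at 12.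

Step 6 (statistical mono-oxidation with an oxidant next to free phenols and a very oxidisable naphthalenediol product). The fallback sets out from 11 and moves the differentiation of the two halves to the robust achiral dialdehyde. Oxidative N-heterocyclic-carbene catalysis (1,3-dimesitylimidazolium chloride 20 mol %, DBU, 3,3',5,5'-tetra-tert-butyl-4,4'-diphenoquinone 1 equiv, THF, rt) converts one aldehyde into an acyl azolium that C-acylates its own dienolate. This gives, after tautomerisation, the mono-naphthol mono-aldehyde 2-hydroxy-3-(7-acetyl-1,8-dihydroxy-6-methylnaphthalen-2-yl)-6-[(2E)-2-methyl-4-oxopent-2-en-1-yl]benzaldehyde F8, with unreacted 11 recycled. The (R)-proline aldol of step 5 on the remaining aldehyde/enone half then comes back to the route directly at 14, so no oxidant ever meets the stereogenic half.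

**Further compounds**
F1 | step 4 | 2,2'-dihydroxy-4,4'-dimethyl-[1,1'-biphenyl]-3,3'-dicarbaldehyde | Cc1ccc(-c2ccc(C)c(C=O)c2O)c(O)c1C=O
F2 | step 4 | 2,2'-bis(methoxymethoxy)-4,4'-dimethyl-[1,1'-biphenyl]-3,3'-dicarbaldehyde | COCOc1c(-c2ccc(C)c(C=O)c2OCOC)ccc(C)c1C=O
F3 | step 4 | dilithium bis{[2-(dimethylamino)ethyl](methyl)amino}methanolate of F2 (chelated α-amino alkoxide at each CHO carbon) | COCOc1c(-c2ccc(C)c(C(O[Li])N(C)CCN(C)C)c2OCOC)ccc(C)c1C(O[Li])N(C)CCN(C)C
F4 | step 4 | 4,4'-bis(lithiomethyl) derivative of F3 | COCOc1c(-c2ccc(C[Li])c(C(O[Li])N(C)CCN(C)C)c2OCOC)ccc(C[Li])c1C(O[Li])N(C)CCN(C)C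
F5 | step 4 | tetralithium bis-adduct of F4 with 6 | COCOc1c(-c2ccc(CC(C)(O[Li])/C=C(\C)OC)c(C(O[Li])N(C)CCN(C)C)c2OCOC)ccc(CC(C)(O[Li])/C=C(\C)OC)c1C(O[Li])N(C)CCN(C)C
F6 | step 5 | 2,2'-bis(tert-butyldimethylsilyloxy)-4,4'-bis[2-methyl-4-(tert-butyldimethylsilyloxy)penta-1,3-dien-1-yl]-[1,1'-biphenyl]-3,3'-dicarbaldehyde (diene isomer mixture) | CC(O[Si](C)(C)C(C)(C)C)=CC(C)=Cc1ccc(-c2ccc(C=C(C)C=C(C)O[Si](C)(C)C(C)(C)C)c(C=O)c2O[Si](C)(C)C(C)(C)C)c(O[Si](C)(C)C(C)(C)C)c1C=O
F7 | step 5 | 1,1',8,8'-tetrakis-O-(tert-butyldimethylsilyl) ether of 12, (1S,1'S,2R,2'R) | CC(C)(C)[Si](C)(C)Oc1c(-c2ccc3c(c2O[Si](C)(C)C(C)(C)C)[C@@H](O[Si](C)(C)C(C)(C)C)[C@H](C(C)=O)C(C)=C3)ccc2c1[C@@H](O[Si](C)(C)C(C)(C)C)[C@H](C(C)=O)C(C)=C2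
F8 | step 6 | 2-hydroxy-3-(7-acetyl-1,8-dihydroxy-6-methylnaphthalen-2-yl)-6-[(2E)-2-methyl-4-oxopent-2-en-1-yl]benzaldehyde | CC(=O)c1c(C)cc2ccc(-c3ccc(C/C(C)=C/C(C)=O)c(C=O)c3O)c(O)c2c1O
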